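**Plan**

1. Cuts, in retrosynthetic order: the C15–O palmitate ester and the C15 alcohol level; the C8=C17 methylene, traced back to a C7=C8 enal with C17 as CHO; then ring B at C9–C10 and C7–C8 in one operation.
2. Enabling feature: in ring B the methyl-bearing quaternary C10 lies between ring-fusion C5 and C9 (which carries the C11–C16 chain), C9 is followed by C8 with its single exocyclic carbon C17, and C7 is plain CH2. This is the imprint of a tertiary ring-A C10 radical adding to the β-carbon of an enal whose enolate then closes on a C7 aldehyde.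
3. The ring-A partner 11 is cut at C19–C7 to a cis-fused 7a-methylhydrindanone, built from 2-methylcyclopent-2-enone by conjugate addition and intramolecular alkylation; the enal 15 comes from methyl geranate.
4. Forward order: ring A (carrying a sacrificial five-membered ring), then ester aldehyde 11; 11 + 15 close ring B and bring in the whole chain; dehydration, 1,2-reduction, reductive allylic transposition, C15 reduction and palmitoylation follow.
5. Stereochemistry: C5 from a catalyst-controlled conjugate addition; C4 from the enforced cis ring fusion; C10 and C9 from substrate control in the annulation; 13E from methyl geranate.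

Key step: step 8

Assumption: the target is taken as the normal-series labdane (4S,5R,9S,10R), the 15-palmitate of methyl isocupressate; labdane numbering is used (ring A C1–C5 and C10, ring B C5–C10, C17 on C8, C18 and ester carbon C19 on C4, C20 on C10, chain C11–C16 on C9).

**Route**

Step 1
Reactants: 1 5-chloropent-1-yne
Product: 3 2-bromo-5-chloropent-1-ene, via 9-[(Z)-2-bromo-5-chloropent-1-enyl]-9-BBN 2 (not isolated)
Conditions: B-bromo-9-BBN, CH2Cl2, 0 °C; then AcOH, 0 °C to rt
Reagents that add atoms: B-bromo-9-borabicyclo[3.3.1]nonane, BrB1C2CCCC1CCC2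
Why: Syn-bromoboration of the terminal alkyne places bromine on the internal carbon and protonolysis of the alkenyl–boron bond with acetic acid leaves the 2-bromo-1-alkene (haloboration–protodeboronation), the primary chloride being inert throughout.

Step 2
Reactants: 3 2-bromo-5-chloropent-1-ene; 4 2-methylcyclopent-2-en-1-one
Product: 7 (2R,3S)-3-(5-chloropent-1-en-2-yl)-2-methylcyclopentan-1-one, via (5-chloropent-1-en-2-yl)lithium 5 (not isolated), via (5-chloropent-1-en-2-yl)magnesium bromide 6 (not isolated)
Conditions: 3, t-BuLi (2 equiv), Et2O, −78 °C; MgBr2·OEt2, −78 to −30 °C; added slowly to 4, Cu(OTf)2 (5 mol %), chiral N-mesityl-N′-(hydroxyalkyl)imidazolinium salt (NHC precursor, 6 mol %, enantiomer chosen for the 3S adduct), Et2O, −30 °C; H2O quench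
Reagents that add atoms: none
Why: Copper–NHC-catalysed asymmetric conjugate addition of a Grignard reagent to an α-methyl cyclic enone, in which the chiral ligand decides the face of attack at the β-carbon and so fixes the future C5 as 3S, while the C2 configuration from protonation is of no consequence because C2 is re-enolised in step 3.

Step 3
Reactants: 7 (2R,3S)-3-(5-chloropent-1-en-2-yl)-2-methylcyclopentan-1-one
Product: 8 (3aR,7aS)-7a-methyl-4-methylideneoctahydro-1H-inden-1-one
Conditions: t-BuOK, t-BuOH/THF, 25 °C
Reagents that add atoms: none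
Why: Intramolecular alkylation of the more substituted potassium enolate by the primary chloride (methylenecyclohexane annulation, 6-(enolendo)-exo-tet) can only deliver the three-carbon tether to the enolate face on which it already sits at C3, so the quaternary methyl centre (future C4) forms cis-fused and the C4/C5 relation is enforced by the ring instead of by an intermolecular alkylation beside a quaternary carbon.

Step 4
Reactants: 8 (3aR,7aS)-7a-methyl-4-methylideneoctahydro-1H-inden-1-one
Product: 10 (3aR,7aS)-2-hydroxy-7a-methyl-4-methylideneoctahydro-1H-inden-1-one, via potassium enolate of the hydrindanone 9 (not isolated)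
Conditions: KN(SiMe3)2, THF, −78 °C; 2-(phenylsulfonyl)-3-phenyloxaziridine, −78 °C; H2O quench
Reagents that add atoms: 2-(phenylsulfonyl)-3-phenyloxaziridine, O=S(=O)(c1ccccc1)N1OC1c1ccccc1
Why: Electrophilic α-hydroxylation of the only enolisable position (C2 of the hydrindanone, the future C7) with a Davis oxaziridine; the new carbinol centre (convex-face attack expected) is irrelevant because this carbon becomes the aldehyde.

Step 5
Reactants: 10 (3aR,7aS)-2-hydroxy-7a-methyl-4-methylideneoctahydro-1H-inden-1-one
Product: 11 methyl (1S,2R)-1-methyl-3-methylidene-2-(2-oxoethyl)cyclohexane-1-carboxylate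
Conditions: Pb(OAc)4, MeOH/PhMe (1:1), 0 °C
Reagents that add atoms: methanol, CO
Why: Criegee-type cleavage of the α-ketol by tetravalent lead through the methyl hemiketal converts the ketone carbon into the C19 methyl ester and the carbinol carbon into the C7 aldehyde without touching C4 or C5, so the ester and the 2-oxoethyl arm stay cis.

Step 6
Reactants: 12 methyl geranate
Product: 14 methyl (2E)-3-methyl-6-oxohex-2-enoate, via methyl geranate 6,7-ozonide 13 (not isolated)
Conditions: O3 (1 equiv), CH2Cl2, −78 °C; then Me2S, −78 °C to rt
Reagents that add atoms: ozone, [O-][O+]=O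
Why: Ozonolysis with reductive work-up is selective for the electron-rich isopropylidene alkene over the conjugated C2=C3 bond, whose E geometry is carried through to 13E of the target.

Step 7
Reactants: 14 methyl (2E)-3-methyl-6-oxohex-2-enoate
Product: 15 methyl (2E,6E)-3-methyl-8-oxoocta-2,6-dienoate
Conditions: Ph3P=CHCHO (1.05 equiv), PhMe, 80 °C
Reagents that add atoms: (triphenylphosphoranylidene)acetaldehyde, O=CC=P(c1ccccc1)(c1ccccc1)c1ccccc1
Why: Wittig olefination with the stabilised formyl ylide gives the E-enal and stops after one homologation because the conjugated product aldehyde is the less electrophilic carbonyl.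

Step 8
Reactants: 11 methyl (1S,2R)-1-methyl-3-methylidene-2-(2-oxoethyl)cyclohexane-1-carboxylate; 15 methyl (2E,6E)-3-methyl-8-oxoocta-2,6-dienoate
Product: 16 dimethyl (13E)-7β-hydroxy-17-oxolabd-13-ene-15,19-dioate (8α-CHO; trans-decalin with 5α-H, 9α-H, 10β-CH3)
Conditions: Fe(acac)3 (30 mol %), PhSiH3 (2.5 equiv, slow addition), 15 (2.5 equiv), EtOH/(CH2OH)2 (5:1), degassed, 25 °C
Reagents that add atoms: none
Why: An iron hydride formed from Fe(acac)3 and PhSiH3 transfers a hydrogen atom to the C20 methylene of 11, the tertiary C10 radical adds to the β-carbon C9 of enal 15 (Giese addition, C9–C10), and the α-formyl radical is reduced by divalent iron to the C8 enolate, which adds to the C7 aldehyde (C7–C8). The closest known reaction type is the iron-hydride hydrogen-atom-transfer radical–polar crossover annulation of alkenyl aldehydes with unsaturated carbonyl acceptors, which gives cyclohexanols bearing a quaternary carbon. Ring B closes by a 6-(enolexo)-exo-trig aldol addition through a chair. C10 is set by entry of the acceptor on the α face, anti to the C5–C6 arm and away from the axial C19 ester that shields the β face, so C20 ends axial and the decalin trans; C9 is set by the topicity of the same addition, where with H9 turned under ring A the flat C8 terminus is expected to take the crowded sector beside C5 and the C11 methylene the open sector beside C1, giving 9α-H and placing C8 next to C7; C8 and C7 arise in the chair closure (all-equatorial expected) and are erased in step 9. The step needs hydrogen-atom transfer to the 1,1-disubstituted alkene and addition at the enal, not the enoate, which is secured because the donor alkene is the only electron-rich one, the enal is in excess and the β,β-disubstituted enoate is a poor radical acceptor. C9 is the one centre not fixed by a ring and is treated as the main risk below.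

Step 9
Reactants: 16 dimethyl (13E)-7β-hydroxy-17-oxolabd-13-ene-15,19-dioate
Product: 18 dimethyl (13E)-17-oxolabda-7,13-diene-15,19-dioate, via C7 mesylate of the aldol 17 (not isolated)
Conditions: MsCl, Et3N, CH2Cl2, 0 °C; then DBU, 25 °C
Reagents that add atoms: none
Why: Mesylation followed by E1cB elimination of the β-mesyloxy aldehyde gives the conjugated C7=C8 enal from any C7/C8 epimer and so erases both transient centres, while C9, which sits on the α-carbon of the enal and is not conjugatively acidified, keeps its configuration.

Step 10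
Reactants: 18 dimethyl (13E)-17-oxolabda-7,13-diene-15,19-dioate
Product: 19 dimethyl (13E)-17-hydroxylabda-7,13-diene-15,19-dioate
Conditions: NaBH4, CeCl3·7H2O, MeOH, −20 °C
Reagents that add atoms: none
Why: Luche 1,2-reduction delivers hydride to the aldehyde carbon only, leaving the C7=C8 alkene, the chain enoate and the C19 ester untouched.

Step 11
Reactants: 19 dimethyl (13E)-17-hydroxylabda-7,13-diene-15,19-dioate
Product: 20 dimethyl (13E)-17-[(methoxycarbonyl)oxy]labda-7,13-diene-15,19-dioate
Conditions: ClCO2Me, pyridine, DMAP (cat.), CH2Cl2, 0 °C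
Reagents that add atoms: methyl chloroformate, COC(=O)Cl
Why: Acylation of the primary allylic alcohol with methyl chloroformate under nucleophilic catalysis gives the carbonate needed for ionisation by palladium.

Step 12
Reactants: 20 dimethyl (13E)-17-[(methoxycarbonyl)oxy]labda-7,13-diene-15,19-dioate
Product: 21 dimethyl (13E)-labda-8(17),13-diene-15,19-dioate
Conditions: Pd2(dba)3·CHCl3 (2.5 mol %), PBu3 (5 mol %), HCO2NH4 (2 equiv), 1,4-dioxane, 100 °C
Reagents that add atoms: none
Why: Zerovalent palladium ionises the carbonate to the C17–C8–C7 π-allyl complex and the formate ligand delivers hydride to the more substituted terminus C7 (Tsuji formate hydrogenolysis of a terminal allylic carbonate with PBu3 as ligand), which leaves the exocyclic C8=C17 methylene; C7 becomes CH2 and C9 is not part of the allyl unit, so no stereocentre is at stake.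

Step 13
Reactants: 21 dimethyl (13E)-labda-8(17),13-diene-15,19-dioate
Product: 22 methyl (13E)-15-hydroxylabda-8(17),13-dien-19-oate
Conditions: i-Bu2AlH (2.2 equiv), CH2Cl2, −78 °C; aq. potassium sodium tartrate
Reagents that add atoms: none
Why: Low-temperature i-Bu2AlH reduction takes the unhindered conjugated C15 ester to the allylic alcohol in a 1,2 sense while the axial, neopentyl C19 ester on the quaternary C4 reacts far more slowly (chemoselective ester reduction).

Step 14
Reactants: 22 methyl (13E)-15-hydroxylabda-8(17),13-dien-19-oate; 23 palmitoyl chloride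
Product: 24 methyl (13E)-15-(hexadecanoyloxy)labda-8(17),13-dien-19-oate
Conditions: pyridine, DMAP (cat.), CH2Cl2, 0 °C to rt
Reagents that add atoms: none
Why: DMAP-catalysed acylation of the primary allylic alcohol with the acid chloride (esterification) completes the palmitate without affecting any stereocentre.

**Compound list**

1 | 5-chloropent-1-yne | C#CCCCCl | starting material
2 | 9-[(Z)-2-bromo-5-chloropent-1-en-1-yl]-9-borabicyclo[3.3.1]nonane (formed in situ) | Br/C(CCCCl)=C\B1C2CCCC1CCC2 | intermediate
3 | 2-bromo-5-chloropent-1-ene | C=C(Br)CCCCl | intermediate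
4 | 2-methylcyclopent-2-en-1-one | CC1=CCCC1=O | starting material
5 | (5-chloropent-1-en-2-yl)lithium (formed in situ) | [Li]C(=C)CCCCl | intermediate
6 | (5-chloropent-1-en-2-yl)magnesium bromide (formed in situ) | Br[Mg]C(=C)CCCCl | intermediate
7 | (2R,3S)-3-(5-chloropent-1-en-2-yl)-2-methylcyclopentan-1-one (trans isomer drawn; the C2 epimer converges in step 3) | O=C1[C@H](C)[C@H](CC1)C(=C)CCCCl | intermediate
8 | (3aR,7aS)-7a-methyl-4-methylideneoctahydro-1H-inden-1-one (cis-fused) | O=C1[C@@]2(C)CCCC(=C)[C@H]2CC1 | intermediate
9 | potassium (3aR,7aS)-7a-methyl-4-methylidene-3a,4,5,6,7,7a-hexahydro-3H-inden-1-olate (formed in situ) | [K+].[O-]C1=CC[C@@H]2C(=C)CCC[C@]12C | intermediate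
10 | (3aR,7aS)-2-hydroxy-7a-methyl-4-methylideneoctahydro-1H-inden-1-one (either C2 epimer) | O=C1[C@@]2(C)CCCC(=C)[C@H]2CC1O | intermediate
11 | methyl (1S,2R)-1-methyl-3-methylidene-2-(2-oxoethyl)cyclohexane-1-carboxylate (ester and arm cis) | COC(=O)[C@@]1(C)CCCC(=C)[C@H]1CC=O | intermediate
12 | methyl geranate, methyl (2E)-3,7-dimethylocta-2,6-dienoate | COC(=O)/C=C(\C)CCC=C(C)C | starting material
13 | methyl (2E)-5-(5,5-dimethyl-1,2,4-trioxolan-3-yl)-3-methylpent-2-enoate (ozonide, formed in situ) | COC(=O)/C=C(\C)CCC1OOC(C)(C)O1 | intermediate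
14 | methyl (2E)-3-methyl-6-oxohex-2-enoate | COC(=O)/C=C(\C)CCC=O | intermediate
15 | methyl (2E,6E)-3-methyl-8-oxoocta-2,6-dienoate | O=C/C=C/CC/C(C)=C/C(=O)OC | intermediate
16 | dimethyl (13E)-7β-hydroxy-17-oxolabd-13-ene-15,19-dioate (7β-OH, 8α-CHO and 9β-chain all equatorial; 5α-H, 10β-CH3, 4β-CO2Me) | O=C[C@@H]1[C@@H](O)C[C@@H]2[C@](C)(CCC[C@]2(C)C(=O)OC)[C@H]1CC/C(C)=C/C(=O)OC | intermediate
17 | C7 methanesulfonate of 16 (formed in situ) | O=C[C@@H]1[C@@H](OS(C)(=O)=O)C[C@@H]2[C@](C)(CCC[C@]2(C)C(=O)OC)[C@H]1CC/C(C)=C/C(=O)OC | intermediate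
18 | dimethyl (13E)-17-oxolabda-7,13-diene-15,19-dioate | O=CC1=CC[C@@H]2[C@](C)(CCC[C@]2(C)C(=O)OC)[C@H]1CC/C(C)=C/C(=O)OC | intermediate
19 | dimethyl (13E)-17-hydroxylabda-7,13-diene-15,19-dioate | OCC1=CC[C@@H]2[C@](C)(CCC[C@]2(C)C(=O)OC)[C@H]1CC/C(C)=C/C(=O)OC | intermediate
20 | dimethyl (13E)-17-[(methoxycarbonyl)oxy]labda-7,13-diene-15,19-dioate | COC(=O)OCC1=CC[C@@H]2[C@](C)(CCC[C@]2(C)C(=O)OC)[C@H]1CC/C(C)=C/C(=O)OC | intermediate
21 | dimethyl (13E)-labda-8(17),13-diene-15,19-dioate | C=C1CC[C@@H]2[C@](C)(CCC[C@]2(C)C(=O)OC)[C@H]1CC/C(C)=C/C(=O)OC | intermediate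
22 | methyl (13E)-15-hydroxylabda-8(17),13-dien-19-oate | C=C1CC[C@@H]2[C@](C)(CCC[C@]2(C)C(=O)OC)[C@H]1CC/C(C)=C/CO | intermediate
23 | palmitoyl chloride (hexadecanoyl chloride) | CCCCCCCCCCCCCCCC(=O)Cl | starting material
24 | methyl (13E)-15-(hexadecanoyloxy)labda-8(17),13-dien-19-oate; methyl (1S,4aR,5S,8aR)-5-[(3E)-5-(hexadecanoyloxy)-3-methylpent-3-en-1-yl]-1,4a-dimethyl-6-methylidenedecahydronaphthalene-1-carboxylate | C=C1CC[C@@H]2[C@](C)(CCC[C@]2(C)C(=O)OC)[C@H]1CC/C(C)=C/COC(=O)CCCCCCCCCCCCCCC | target

**Totals**

Total step count: 14.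
Longest linear sequence: 12 steps (steps 1–5, then 8–14); the enal branch (steps 6 and 7) joins at step 8.

**Steps most likely to fail**

Step 8. The radical addition may show weak control over which enal face bonds to C10, so part of the material would carry the C9 chain axial; direct reduction of the enal by hydrogen-atom transfer may also compete. C9 cannot be equilibrated in 16 or 18, so the fallback moves the problem to thermodynamic control at an 8-ketone. It sets out from 21, which would then be accompanied by its C9 epimer dimethyl (13E)-9-epi-labda-8(17),13-diene-15,19-dioate F1. Ozonolysis with one equivalent of O3 in CH2Cl2/pyridine at −78 °C cleaves the 1,1-disubstituted alkene ahead of the enoate and should give the 17-nor ketones, dimethyl (13E)-8-oxo-17-nor-9-epi-labd-13-ene-15,19-dioate F2 and dimethyl (13E)-8-oxo-17-norlabd-13-ene-15,19-dioate F3. Mild base (DBU, PhMe, 60 °C) should equilibrate F2 into F3, in which the chain is equatorial. Wittig methylenation of F3 (Ph3P=CH2 from Ph3PCH3Br and t-BuOK, THF) comes back to the route at 21 as the single 9α-H isomer.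

Step 2. Enantioselection may erode because the α-branched alkenyl Grignard reagent adds partly through a pathway not controlled by the ligand. The fallback replaces catalyst control by a stoichiometric sulfoxide auxiliary and sets out from 3. Reagent 6, made as in step 2, is added at −78 °C in THF to the known enone (R)-2-[(4-methylphenyl)sulfinyl]cyclopent-2-en-1-one F4; the sulfoxide enantiomer is the one expected on the chelate model to give the required C3 configuration. The resulting α-sulfinyl enolate is methylated in the same flask with MeI to give (3R)-3-(5-chloropent-1-en-2-yl)-2-methyl-2-[(R)-(4-methylphenyl)sulfinyl]cyclopentan-1-one F5. Reductive removal of the sulfinyl group with aluminium amalgam in aqueous THF comes back to the route at 7.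

Step 12. Hydride may be delivered to the primary allyl terminus C17, or a palladium hydride may move the new exocyclic alkene into the ring. The fallback is a metal-free reductive 1,3-transposition and sets out from 19. Mitsunobu displacement with 2-nitrobenzenesulfonylhydrazine (PPh3, diethyl azodicarboxylate, THF, −30 °C) should give the N-allylic sulfonylhydrazine, dimethyl (13E)-17-[1-(2-nitrobenzenesulfonyl)hydrazinyl]labda-7,13-diene-15,19-dioate F6. On warming it loses the sulfinate to give the monoalkyl diazene, dimethyl (13E)-17-diazenyllabda-7,13-diene-15,19-dioate F7. F7 expels dinitrogen in a retro-ene shift that puts hydrogen on C7 and the double bond at C8=C17, coming back to the route at 21.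

**Further compounds**

F1 | step 8 | dimethyl (13E)-9-epi-labda-8(17),13-diene-15,19-dioate | C=C1CC[C@@H]2[C@](C)(CCC[C@]2(C)C(=O)OC)[C@@H]1CC/C(C)=C/C(=O)OC
F2 | step 8 | dimethyl (13E)-8-oxo-17-nor-9-epi-labd-13-ene-15,19-dioate | O=C1CC[C@@H]2[C@](C)(CCC[C@]2(C)C(=O)OC)[C@@H]1CC/C(C)=C/C(=O)OC
F3 | step 8 | dimethyl (13E)-8-oxo-17-norlabd-13-ene-15,19-dioate | O=C1CC[C@@H]2[C@](C)(CCC[C@]2(C)C(=O)OC)[C@H]1CC/C(C)=C/C(=O)OC
F4 | step 2 | (R)-2-[(4-methylphenyl)sulfinyl]cyclopent-2-en-1-one | O=C1CCC=C1[S@](=O)c1ccc(C)cc1
F5 | step 2 | (3R)-3-(5-chloropent-1-en-2-yl)-2-methyl-2-[(R)-(4-methylphenyl)sulfinyl]cyclopentan-1-one (C2 epimers) | O=C1C(C)([S@](=O)c2ccc(C)cc2)[C@H](CC1)C(=C)CCCCl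
F6 | step 12 | dimethyl (13E)-17-[1-(2-nitrobenzenesulfonyl)hydrazinyl]labda-7,13-diene-15,19-dioate | NN(CC1=CC[C@@H]2[C@](C)(CCC[C@]2(C)C(=O)OC)[C@H]1CC/C(C)=C/C(=O)OC)S(=O)(=O)c1ccccc1[N+](=O)[O-]
F7 | step 12 | dimethyl (13E)-17-diazenyllabda-7,13-diene-15,19-dioate | N=NCC1=CC[C@@H]2[C@](C)(CCC[C@]2(C)C(=O)OC)[C@H]1CC/C(C)=C/C(=O)OC
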